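Cuts: the three O–Si bonds come off last; ring C is then opened at O1–C2 and C4–C4a together, which gives ring A as iodophenol 6 and ring B with its C2–C3–C4 chain as enoyl Weinreb amide 23; 23 is cut at the diene (olefination of a C2″ aldehyde), at O1″–C2″ of the chroman (epoxide opening) and at the ArCH2CH2–C(sp2) bond (B-alkyl Suzuki coupling).
Enabling feature: O1 and the neighbouring ring carbon C4a of ring A become, after iodine–lithium exchange, an ortho-lithiated phenoxide (a 1,3-C,O-dinucleophile); C4 (acyl carbon) and C2 (β-carbon) of the enoyl chain are the matching 1,3-dielectrophile; O5 and O7 are silylated, so only O1 can close ring C and the prenyl group can only end up at C6.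
Forward order: ring A is prenylated, silylated, freed at O1 and iodinated (steps 1–4); the chroman of ring B is closed on a benzaldehyde core by phenol opening of a Sharpless epoxide and the diene is then attached (steps 5–15); rings A and B are joined while ring C forms (step 16); desilylation gives the target (step 17).
Stereochemistry: C2″ (S) comes from Sharpless epoxidation of a Z-allylic alcohol with L-(+)-diethyl tartrate and inversion at the tertiary epoxide carbon on chroman closure; C2 (S) is set in step 16 by a cinchona thiourea that steers the oxa-Michael closure, on which both alkene geometries of the open-chain enone converge.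

Key step: step 16

Remark on numbering: O1, C2, C3, C4, C4a, C5 to C8 and C8a are the atoms of rings C and A of the flavanone; double-primed numbers belong to the chroman of ring B.
Remark on materials: 3-bromo-4,5-dihydroxybenzaldehyde (7) is taken as purchased; 2-prenylphloroglucinol, (Z)-3-iodobut-2-en-1-ol and diethyl prenylphosphonate are made (steps 1, 9, 14) so that the route does not depend on their supply.
Remark on step 16: the sense of induction of the thiourea is checked on a model compound; the quinine- or quinidine-derived pseudoenantiomer is then chosen to deliver 26.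

Step 1
Reactants: 1 phloroglucinol (benzene-1,3,5-triol); 2 prenyl bromide (1-bromo-3-methylbut-2-ene)
Product: 3 2-(3-methylbut-2-en-1-yl)benzene-1,3,5-triol
Conditions: DBU (1.0 equiv), THF, 0 °C to rt, 1 in excess
Reagents that add atoms: none
Why: C-alkylation of the phloroglucinol anion by the allylic bromide (Friedel–Crafts-type C-prenylation) is a known route to 2-prenylphloroglucinol, and an excess of 1 should hold back double prenylation.

Step 2
Reactants: 3 2-(3-methylbut-2-en-1-yl)benzene-1,3,5-triol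
Product: 4 1,3,5-tris(tert-butyldimethylsilyloxy)-2-(3-methylbut-2-en-1-yl)benzene
Conditions: TBSCl (3.6 equiv), imidazole, DMF, rt to 40 °C
Reagents that add atoms: tert-butyldimethylsilyl chloride, CC(C)(C)[Si](C)(C)Cl
Why: Corey silylation of all three phenols masks O5 and O7 for the rest of the route and prepares the steric differentiation of O1.

Step 3
Reactants: 4 1,3,5-tris(tert-butyldimethylsilyloxy)-2-(3-methylbut-2-en-1-yl)benzene
Product: 5 3,5-bis(tert-butyldimethylsilyloxy)-4-(3-methylbut-2-en-1-yl)phenol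
Conditions: Cs2CO3 (0.5 equiv), DMF/H2O (10:1), 0 °C, stopped at mono-desilylation
Reagents that add atoms: none
Why: base-mediated cleavage of an aryl silyl ether should be fastest at the oxygen para to the prenyl group, whose silicon has no ortho neighbour, whereas the two silyl ethers that flank the prenyl group are shielded, so mono-desilylation at the future O1 is expected.

Step 4
Reactants: 5 3,5-bis(tert-butyldimethylsilyloxy)-4-(3-methylbut-2-en-1-yl)phenol
Product: 6 3,5-bis(tert-butyldimethylsilyloxy)-2-iodo-4-(3-methylbut-2-en-1-yl)phenol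
Conditions: N-iodosuccinimide (1.0 equiv), CH2Cl2, −40 to 0 °C
Reagents that add atoms: N-iodosuccinimide, O=C1CCC(=O)N1I
Why: electrophilic aromatic iodination of the phenol goes ortho to the free hydroxyl (para is blocked by prenyl and both ortho sites are equivalent), and this very electron-rich ring should outpace the trisubstituted alkene, which has no free neighbouring hydroxyl for iodoetherification.

Step 5
Reactants: 7 3-bromo-4,5-dihydroxybenzaldehyde
Product: 8 3-bromo-5-hydroxy-4-(4-methoxybenzyloxy)benzaldehyde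
Conditions: 4-methoxybenzyl chloride (1.05 equiv), NaHCO3, NaI (cat.), DMF, 40 °C
Reagents that add atoms: 4-methoxybenzyl chloride, COc1ccc(CCl)cc1
Why: Williamson etherification with a weak base ionises only the more acidic hydroxyl para to the formyl group, as in the known 4-O-selective benzylation of protocatechualdehydes, so the oxygen that will become O1″ receives the temporary 4-methoxybenzyl group.

Step 6
Reactants: 8 3-bromo-5-hydroxy-4-(4-methoxybenzyloxy)benzaldehyde
Product: 9 3-bromo-4-(4-methoxybenzyloxy)-5-(triisopropylsilyloxy)benzaldehyde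
Conditions: TIPSCl, imidazole, DMF, rt
Reagents that add atoms: triisopropylsilyl chloride, CC(C)[Si](Cl)(C(C)C)C(C)C
Why: silylation of the remaining phenol (the future 8″-OH) gives a bulky aryl silyl ether that should withstand the basic cross-coupling steps.

Step 7
Reactants: 9 3-bromo-4-(4-methoxybenzyloxy)-5-(triisopropylsilyloxy)benzaldehyde
Product: 10 (E)-3-[3-bromo-4-(4-methoxybenzyloxy)-5-(triisopropylsilyloxy)phenyl]-N-methoxy-N-methylprop-2-enamide
Conditions: diethyl [2-(methoxy(methyl)amino)-2-oxoethyl]phosphonate, NaH, THF, 0 °C to rt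
Reagents that add atoms: diethyl [2-(methoxy(methyl)amino)-2-oxoethyl]phosphonate, CCOP(=O)(CC(=O)N(C)OC)OCC
Why: Horner–Wadsworth–Emmons olefination with the stabilised phosphonate anion gives the E-enamide and installs C2–C3–C4 of the flavanone as a Weinreb amide.

Step 8
Reactants: 10 (E)-3-[3-bromo-4-(4-methoxybenzyloxy)-5-(triisopropylsilyloxy)phenyl]-N-methoxy-N-methylprop-2-enamide
Product: 11 (E)-3-[3-ethenyl-4-(4-methoxybenzyloxy)-5-(triisopropylsilyloxy)phenyl]-N-methoxy-N-methylprop-2-enamide
Conditions: vinylboronic acid pinacol ester, Pd(dppf)Cl2 (5 mol%), K2CO3, 1,4-dioxane/H2O, 80 °C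
Reagents that add atoms: 4,4,5,5-tetramethyl-2-vinyl-1,3,2-dioxaborolane, C=CB1OC(C)(C)C(C)(C)O1
Why: Suzuki–Miyaura coupling of the aryl bromide with the vinylboronate, which the hindered aryl silyl ether and the Weinreb amide should tolerate.

Step 9
Reactants: 12 but-2-yn-1-ol
Product: 14 (Z)-3-iodobut-2-en-1-ol, via cyclic alkenylalanate 13 (not isolated)
Conditions: NaAlH2(OCH2CH2OMe)2, Et2O, 0 °C to rt; then I2, THF, −78 °C
Reagents that add atoms: iodine, II
Why: hydroxyl-directed trans-hydroalumination of the propargylic alcohol places aluminium at C3 in a five-membered alkoxyalanate, and iodinolysis with retention gives the Z-iodide.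

Step 10
Reactants: 11 (E)-3-[3-ethenyl-4-(4-methoxybenzyloxy)-5-(triisopropylsilyloxy)phenyl]-N-methoxy-N-methylprop-2-enamide; 14 (Z)-3-iodobut-2-en-1-ol
Product: 16 (E)-3-{3-[(3Z)-5-hydroxy-3-methylpent-3-en-1-yl]-4-(4-methoxybenzyloxy)-5-(triisopropylsilyloxy)phenyl}-N-methoxy-N-methylprop-2-enamide, via B-alkyl-9-BBN 15 (not isolated)
Conditions: 9-BBN, THF, rt; then 14, Pd(dppf)Cl2 (5 mol%), AsPh3, Cs2CO3, DMF/H2O, rt
Reagents that add atoms: none
Why: 9-BBN hydroborates the styrene at the terminal carbon and leaves the electron-poor enamide alone, and B-alkyl Suzuki–Miyaura coupling of the alkylborane with the vinyl iodide proceeds with retention, so the arylethyl chain ends cis to CH2OH (a Z-alkene of the nerol type).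

Step 11
Reactants: 16 (E)-3-{3-[(3Z)-5-hydroxy-3-methylpent-3-en-1-yl]-4-(4-methoxybenzyloxy)-5-(triisopropylsilyloxy)phenyl}-N-methoxy-N-methylprop-2-enamide
Product: 17 (E)-3-{3-[2-[(2R,3S)-3-(hydroxymethyl)-2-methyloxiran-2-yl]ethyl]-4-(4-methoxybenzyloxy)-5-(triisopropylsilyloxy)phenyl}-N-methoxy-N-methylprop-2-enamide
Conditions: Ti(OiPr)4 (20 mol%), L-(+)-diethyl tartrate (24 mol%), t-BuOOH (2 equiv), 4 Å molecular sieves, CH2Cl2, −20 °C
Reagents that add atoms: tert-butyl hydroperoxide, CC(C)(C)OO
Why: Sharpless asymmetric epoxidation, in which the titanium tartrate epoxidises only the allylic alcohol (the enamide alkene is electron-poor and has no directing hydroxyl) and L-(+)-diethyl tartrate sets both new stereocentres, Z-trisubstituted allylic alcohols of the nerol type being known to give the (2S,3R)-epoxy alcohol (allylic-alcohol numbering).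

Step 12
Reactants: 17 (E)-3-{3-[2-[(2R,3S)-3-(hydroxymethyl)-2-methyloxiran-2-yl]ethyl]-4-(4-methoxybenzyloxy)-5-(triisopropylsilyloxy)phenyl}-N-methoxy-N-methylprop-2-enamide
Product: 19 (E)-3-{(2S)-2-[(1S)-1,2-dihydroxyethyl]-2-methyl-8-(triisopropylsilyloxy)chroman-6-yl}-N-methoxy-N-methylprop-2-enamide, via phenol epoxy alcohol 18 (not isolated)
Conditions: DDQ (1.2 equiv), CH2Cl2/pH 7 buffer, 0 °C; then camphorsulfonic acid (10 mol%), CH2Cl2, 0 °C
Reagents that add atoms: none
Why: oxidative removal of the 4-methoxybenzyl ether by DDQ frees the phenol, and acid-catalysed epoxide opening then closes the chroman ring in the 6-exo-tet mode at the tertiary carbon with inversion (the only phenol-to-epoxide closure that gives a six-membered ring), which turns the R-configured epoxide carbon into the S-configured C2″ while the secondary carbinol keeps its configuration.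

Step 13
Reactants: 19 (E)-3-{(2S)-2-[(1S)-1,2-dihydroxyethyl]-2-methyl-8-(triisopropylsilyloxy)chroman-6-yl}-N-methoxy-N-methylprop-2-enamide
Product: 20 (E)-3-[(2S)-2-formyl-2-methyl-8-(triisopropylsilyloxy)chroman-6-yl]-N-methoxy-N-methylprop-2-enamide
Conditions: NaIO4, THF/H2O, 0 °C
Reagents that add atoms: none
Why: Malaprade glycol cleavage with periodate removes the terminal carbon and leaves a quaternary α-aryloxy aldehyde that cannot enolise, so C2″ is not at risk.

Step 14
Reactants: 2 prenyl bromide (1-bromo-3-methylbut-2-ene)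
Product: 21 diethyl (3-methylbut-2-en-1-yl)phosphonate
Conditions: P(OEt)3 (neat), 130 °C
Reagents that add atoms: triethyl phosphite, CCOP(OCC)OCC
Why: Michaelis–Arbuzov reaction of the primary allylic bromide with triethyl phosphite gives the prenylphosphonate.

Step 15
Reactants: 20 (E)-3-[(2S)-2-formyl-2-methyl-8-(triisopropylsilyloxy)chroman-6-yl]-N-methoxy-N-methylprop-2-enamide; 21 diethyl (3-methylbut-2-en-1-yl)phosphonate
Product: 23 (E)-N-methoxy-N-methyl-3-{(2S)-2-methyl-2-[(1E)-4-methylpenta-1,3-dien-1-yl]-8-(triisopropylsilyloxy)chroman-6-yl}prop-2-enamide, via lithiated phosphonate 22 (not isolated)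
Conditions: n-BuLi, THF/DMPU, −78 °C; then 20, −78 °C to rt
Reagents that add atoms: none
Why: Horner–Wadsworth–Emmons olefination with the allylic phosphonate anion, which should react through its α-carbon with the aldehyde (far more electrophilic than the Weinreb amide) and give the E-alkene by reversible addition and elimination through the less crowded oxaphosphetane, as is usual for allylic phosphonates and α-branched aldehydes.

Step 16
Reactants: 6 3,5-bis(tert-butyldimethylsilyloxy)-2-iodo-4-(3-methylbut-2-en-1-yl)phenol; 23 (E)-N-methoxy-N-methyl-3-{(2S)-2-methyl-2-[(1E)-4-methylpenta-1,3-dien-1-yl]-8-(triisopropylsilyloxy)chroman-6-yl}prop-2-enamide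
Product: 26 (2S)-5,7-bis(tert-butyldimethylsilyloxy)-6-(3-methylbut-2-en-1-yl)-2-{(2S)-2-methyl-2-[(1E)-4-methylpenta-1,3-dien-1-yl]-8-(triisopropylsilyloxy)chroman-6-yl}chroman-4-one, via dilithio phenoxide 24 (not isolated), via 2′-hydroxychalcone 25 (not isolated)
Conditions: t-BuLi (3.0 equiv), Et2O, −78 °C; 23 in toluene, −78 to −30 °C; AcOH (2.0 equiv); then 9-amino(9-deoxy)epi-quinine or 9-amino(9-deoxy)epi-quinidine N′-[3,5-bis(trifluoromethyl)phenyl]thiourea (20 mol%, the pseudoenantiomer that leads to the 2S series), toluene, −30 to 0 °C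
Reagents that add atoms: none
Why: Proposed new method: t-BuLi deprotonates O1–H and exchanges iodine for lithium, so that 6 becomes the ortho-lithiated phenoxide 24, whose C4a carbanion adds to the carbonyl of Weinreb amide 23 (C4–C4a bond; the lithium N,O-chelate prevents over-addition and conjugate addition), and acetic acid then releases 2′-hydroxychalcone 25, which the thiourea closes by oxa-Michael addition of O1 to C2 (O1–C2 bond). The closest known reaction types are the enone synthesis from aryllithiums and α,β-unsaturated Weinreb amides and the cyclisation of 2′-hydroxychalcones to flavanones under cinchona thiourea or chiral ion-pair catalysis; what is new is their merger into one [3+3] annulation and the use of an unactivated 6′-silyloxy chalcone. Ring C closes in the 6-endo-trig mode, the 5-exo alternative through C3 being electronically mismatched, and the closed form should be favoured because the di-ortho-oxygenated aryl ketone of 25 is twisted out of conjugation with the enone. C2 is the only new stereocentre and is set by the catalyst, whose thiourea binds the C4 carbonyl while its quinuclidine holds the O1 phenol as an ion pair, so that O1 is delivered to one face of the enone regardless of the remote C2″ centre and of the E or Z geometry of 25. The step needs C- over O-acylation (secured by the C–Li bond at C4a), 1,2- over 1,4-addition (Weinreb amide), closure through O1 and not O5 (O5 is silylated, hence only the 6-prenyl isomer) and facial control at C2 (catalyst; lithium acetate and iodide are insoluble in ether–toluene, which should keep the uncatalysed closure slow).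

Step 17
Reactants: 26 (2S)-5,7-bis(tert-butyldimethylsilyloxy)-6-(3-methylbut-2-en-1-yl)-2-{(2S)-2-methyl-2-[(1E)-4-methylpenta-1,3-dien-1-yl]-8-(triisopropylsilyloxy)chroman-6-yl}chroman-4-one
Product: 27 (2S)-5,7-dihydroxy-2-{(2S)-8-hydroxy-2-methyl-2-[(1E)-4-methylpenta-1,3-dien-1-yl]chroman-6-yl}-6-(3-methylbut-2-en-1-yl)chroman-4-one
Conditions: Bu4NF (3.6 equiv), AcOH (3.6 equiv), THF, 0 °C to rt
Reagents that add atoms: none
Why: fluoride-mediated cleavage of the three aryl silyl ethers, in which the acetic acid buffer keeps the liberated phenols protonated, which should prevent retro-oxa-Michael epimerisation at C2 and spare the acid-labile dienylic tertiary ether and the prenyl group.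

Compound list
1 | phloroglucinol (benzene-1,3,5-triol) | Oc1cc(O)cc(O)c1 | starting material
2 | prenyl bromide (1-bromo-3-methylbut-2-ene) | CC(C)=CCBr | starting material
3 | 2-(3-methylbut-2-en-1-yl)benzene-1,3,5-triol | CC(C)=CCc1c(O)cc(O)cc1O | intermediate
4 | 1,3,5-tris(tert-butyldimethylsilyloxy)-2-(3-methylbut-2-en-1-yl)benzene | CC(C)=CCc1c(O[Si](C)(C)C(C)(C)C)cc(O[Si](C)(C)C(C)(C)C)cc1O[Si](C)(C)C(C)(C)C | intermediate
5 | 3,5-bis(tert-butyldimethylsilyloxy)-4-(3-methylbut-2-en-1-yl)phenol | CC(C)=CCc1c(O[Si](C)(C)C(C)(C)C)cc(O)cc1O[Si](C)(C)C(C)(C)C | intermediate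
6 | 3,5-bis(tert-butyldimethylsilyloxy)-2-iodo-4-(3-methylbut-2-en-1-yl)phenol | CC(C)=CCc1c(O[Si](C)(C)C(C)(C)C)cc(O)c(I)c1O[Si](C)(C)C(C)(C)C | intermediate
7 | 3-bromo-4,5-dihydroxybenzaldehyde | O=Cc1cc(O)c(O)c(Br)c1 | starting material
8 | 3-bromo-5-hydroxy-4-(4-methoxybenzyloxy)benzaldehyde | O=Cc1cc(O)c(OCc2ccc(OC)cc2)c(Br)c1 | intermediate
9 | 3-bromo-4-(4-methoxybenzyloxy)-5-(triisopropylsilyloxy)benzaldehyde | O=Cc1cc(O[Si](C(C)C)(C(C)C)C(C)C)c(OCc2ccc(OC)cc2)c(Br)c1 | intermediate
10 | (E)-3-[3-bromo-4-(4-methoxybenzyloxy)-5-(triisopropylsilyloxy)phenyl]-N-methoxy-N-methylprop-2-enamide | CON(C)C(=O)/C=C/c1cc(O[Si](C(C)C)(C(C)C)C(C)C)c(OCc2ccc(OC)cc2)c(Br)c1 | intermediate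
11 | (E)-3-[3-ethenyl-4-(4-methoxybenzyloxy)-5-(triisopropylsilyloxy)phenyl]-N-methoxy-N-methylprop-2-enamide | CON(C)C(=O)/C=C/c1cc(O[Si](C(C)C)(C(C)C)C(C)C)c(OCc2ccc(OC)cc2)c(C=C)c1 | intermediate
12 | but-2-yn-1-ol | CC#CCO | starting material
13 | sodium 2,2-bis(2-methoxyethoxy)-3-methyl-2,5-dihydro-1,2-oxaaluminol-2-uide (cyclic alkenylalanate, Al bound to the oxygen and to C3 of the butenol) | [Na+].CC1=CCO[Al-]1(OCCOC)OCCOC | intermediate (not isolated)
14 | (Z)-3-iodobut-2-en-1-ol | C/C(I)=C/CO | intermediate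
15 | 9-{2-[5-[(E)-3-(methoxy(methyl)amino)-3-oxoprop-1-enyl]-2-(4-methoxybenzyloxy)-3-(triisopropylsilyloxy)phenyl]ethyl}-9-borabicyclo[3.3.1]nonane | CON(C)C(=O)/C=C/c1cc(O[Si](C(C)C)(C(C)C)C(C)C)c(OCc2ccc(OC)cc2)c(CCB2C3CCCC2CCC3)c1 | intermediate (not isolated)
16 | (E)-3-{3-[(3Z)-5-hydroxy-3-methylpent-3-en-1-yl]-4-(4-methoxybenzyloxy)-5-(triisopropylsilyloxy)phenyl}-N-methoxy-N-methylprop-2-enamide | CON(C)C(=O)/C=C/c1cc(O[Si](C(C)C)(C(C)C)C(C)C)c(OCc2ccc(OC)cc2)c(CC/C(C)=C\CO)c1 | intermediate
17 | (E)-3-{3-[2-[(2R,3S)-3-(hydroxymethyl)-2-methyloxiran-2-yl]ethyl]-4-(4-methoxybenzyloxy)-5-(triisopropylsilyloxy)phenyl}-N-methoxy-N-methylprop-2-enamide | CON(C)C(=O)/C=C/c1cc(O[Si](C(C)C)(C(C)C)C(C)C)c(OCc2ccc(OC)cc2)c(CC[C@@]2(C)O[C@H]2CO)c1 | intermediate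
18 | (E)-3-{4-hydroxy-3-[2-[(2R,3S)-3-(hydroxymethyl)-2-methyloxiran-2-yl]ethyl]-5-(triisopropylsilyloxy)phenyl}-N-methoxy-N-methylprop-2-enamide | CON(C)C(=O)/C=C/c1cc(O[Si](C(C)C)(C(C)C)C(C)C)c(O)c(CC[C@@]2(C)O[C@H]2CO)c1 | intermediate (not isolated)
19 | (E)-3-{(2S)-2-[(1S)-1,2-dihydroxyethyl]-2-methyl-8-(triisopropylsilyloxy)chroman-6-yl}-N-methoxy-N-methylprop-2-enamide | CON(C)C(=O)/C=C/c1cc2c(c(O[Si](C(C)C)(C(C)C)C(C)C)c1)O[C@](C)([C@@H](O)CO)CC2 | intermediate
20 | (E)-3-[(2S)-2-formyl-2-methyl-8-(triisopropylsilyloxy)chroman-6-yl]-N-methoxy-N-methylprop-2-enamide | CON(C)C(=O)/C=C/c1cc2c(c(O[Si](C(C)C)(C(C)C)C(C)C)c1)O[C@](C)(C=O)CC2 | intermediate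
21 | diethyl (3-methylbut-2-en-1-yl)phosphonate | CCOP(=O)(CC=C(C)C)OCC | intermediate
22 | diethyl (1-lithio-3-methylbut-2-en-1-yl)phosphonate | CCOP(=O)(OCC)C([Li])C=C(C)C | intermediate (not isolated)
23 | (E)-N-methoxy-N-methyl-3-{(2S)-2-methyl-2-[(1E)-4-methylpenta-1,3-dien-1-yl]-8-(triisopropylsilyloxy)chroman-6-yl}prop-2-enamide | CON(C)C(=O)/C=C/c1cc2c(c(O[Si](C(C)C)(C(C)C)C(C)C)c1)O[C@](C)(/C=C/C=C(C)C)CC2 | intermediate
24 | lithium 3,5-bis(tert-butyldimethylsilyloxy)-2-lithio-4-(3-methylbut-2-en-1-yl)phenoxide | CC(C)=CCc1c(O[Si](C)(C)C(C)(C)C)cc(O[Li])c([Li])c1O[Si](C)(C)C(C)(C)C | intermediate (not isolated)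
25 | (E)-1-[2,4-bis(tert-butyldimethylsilyloxy)-6-hydroxy-3-(3-methylbut-2-en-1-yl)phenyl]-3-{(2S)-2-methyl-2-[(1E)-4-methylpenta-1,3-dien-1-yl]-8-(triisopropylsilyloxy)chroman-6-yl}prop-2-en-1-one | CC(C)=CCc1c(O[Si](C)(C)C(C)(C)C)cc(O)c(C(=O)/C=C/c2cc3c(c(O[Si](C(C)C)(C(C)C)C(C)C)c2)O[C@](C)(/C=C/C=C(C)C)CC3)c1O[Si](C)(C)C(C)(C)C | intermediate (not isolated)
26 | (2S)-5,7-bis(tert-butyldimethylsilyloxy)-6-(3-methylbut-2-en-1-yl)-2-{(2S)-2-methyl-2-[(1E)-4-methylpenta-1,3-dien-1-yl]-8-(triisopropylsilyloxy)chroman-6-yl}chroman-4-one | CC(C)=C/C=C/[C@]1(C)CCc2cc([C@@H]3CC(=O)c4c(cc(O[Si](C)(C)C(C)(C)C)c(CC=C(C)C)c4O[Si](C)(C)C(C)(C)C)O3)cc(O[Si](C(C)C)(C(C)C)C(C)C)c2O1 | intermediate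
27 | (2S)-5,7-dihydroxy-2-{(2S)-8-hydroxy-2-methyl-2-[(1E)-4-methylpenta-1,3-dien-1-yl]chroman-6-yl}-6-(3-methylbut-2-en-1-yl)chroman-4-one | CC(C)=C/C=C/[C@]1(C)CCc2cc([C@@H]3CC(=O)c4c(cc(O)c(CC=C(C)C)c4O)O3)cc(O)c2O1 | target

Total step count: 17
Longest linear sequence: 11 steps (7 to 27 through steps 5, 6, 7, 8, 10, 11, 12, 13, 15, 16, 17)

Steps most likely to fail

Step 16 (Proposed new method). What may go wrong: poor facial selectivity in the oxa-Michael closure, a background closure carried by lithium salts, or silyl migration from oxygen to carbon in 24 before the acylation. Fallback, from 6 and 23 back to 26: the lithiation of 6 and the acylation with 23 are run as in step 16 but worked up with aqueous NH4Cl, so that chalcone 25 is isolated (addition of an aryllithium to a Weinreb amide). NaOAc in EtOH at 60 °C then closes ring C without stereocontrol and should give 26 together with its C2 epimer, the (2R)-flavanone F1. The pair is resolved by asymmetric transfer hydrogenation of flavanones, a known kinetic resolution, with RhCl(C5Me5)[(R,R)-TsDPEN] and HCO2H/Et3N, the catalyst enantiomer being the one that reduces the 2R series; this turns F1 into the cis-flavan-4-ol F2 and leaves 26, where the route is rejoined. F2 can be returned to the pool by Dess–Martin oxidation and NaOAc equilibration.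

Step 15. What may go wrong: attack through the γ-carbon of the allylic phosphonate anion, slow elimination of the β-oxido phosphonate, or low E selectivity at the new double bond. Fallback, from 20 back to 23: Wittig reaction of 20 with the stabilised ylide Ph3P=CHCHO in toluene at 80 °C should give the E-enal F3, and a second Wittig reaction with Ph3P=C(CH3)2 (from isopropyltriphenylphosphonium iodide and n-BuLi, THF, −78 °C), which creates no new alkene geometry, gives 23.

Step 3. What may go wrong: poor site selectivity, that is cleavage of one of the hindered silyl ethers or loss of a second silyl group. Fallback, from 3 back to 5: the differentiation is moved to the protection stage. Pivaloyl chloride (1.0 equiv), pyridine, CH2Cl2, −40 °C should acylate the unhindered hydroxyl para to the prenyl group and give the pivalate F4; TBSOTf and 2,6-lutidine silylate the two remaining phenols to the bis-silyl pivalate F5; i-Bu2AlH in CH2Cl2 at −78 °C removes the pivalate reductively without touching the aryl silyl ethers and gives 5.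

Further compounds
F1 | step 16 | (2R)-5,7-bis(tert-butyldimethylsilyloxy)-6-(3-methylbut-2-en-1-yl)-2-{(2S)-2-methyl-2-[(1E)-4-methylpenta-1,3-dien-1-yl]-8-(triisopropylsilyloxy)chroman-6-yl}chroman-4-one | CC(C)=C/C=C/[C@]1(C)CCc2cc([C@H]3CC(=O)c4c(cc(O[Si](C)(C)C(C)(C)C)c(CC=C(C)C)c4O[Si](C)(C)C(C)(C)C)O3)cc(O[Si](C(C)C)(C(C)C)C(C)C)c2O1
F2 | step 16 | (2R,4R)-5,7-bis(tert-butyldimethylsilyloxy)-6-(3-methylbut-2-en-1-yl)-2-{(2S)-2-methyl-2-[(1E)-4-methylpenta-1,3-dien-1-yl]-8-(triisopropylsilyloxy)chroman-6-yl}chroman-4-ol (2,4-cis) | CC(C)=C/C=C/[C@]1(C)CCc2cc([C@H]3C[C@@H](O)c4c(cc(O[Si](C)(C)C(C)(C)C)c(CC=C(C)C)c4O[Si](C)(C)C(C)(C)C)O3)cc(O[Si](C(C)C)(C(C)C)C(C)C)c2O1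
F3 | step 15 | (E)-N-methoxy-N-methyl-3-{(2S)-2-methyl-2-[(1E)-3-oxoprop-1-en-1-yl]-8-(triisopropylsilyloxy)chroman-6-yl}prop-2-enamide | CON(C)C(=O)/C=C/c1cc2c(c(O[Si](C(C)C)(C(C)C)C(C)C)c1)O[C@](C)(/C=C/C=O)CC2
F4 | step 3 | 3,5-dihydroxy-4-(3-methylbut-2-en-1-yl)phenyl 2,2-dimethylpropanoate | CC(C)=CCc1c(O)cc(OC(=O)C(C)(C)C)cc1O
F5 | step 3 | 3,5-bis(tert-butyldimethylsilyloxy)-4-(3-methylbut-2-en-1-yl)phenyl 2,2-dimethylpropanoate | CC(C)=CCc1c(O[Si](C)(C)C(C)(C)C)cc(OC(=O)C(C)(C)C)cc1O[Si](C)(C)C(C)(C)C
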